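**Retrosynthetic overview**

1. The last bond is C5–C6. An intramolecular Nozaki–Hiyama–Kishi coupling (Z-vinyl iodide + aldehyde) closes the ten-membered carbocycle first, and the C6 alkoxide then closes the α-methylene-γ-lactone onto the C12 acrylate ester in the same operation.
2. Before that, the C9 acetate and the C8 (S)-2,3-dihydroxy-2-methylpropanoate (carried as its acetonide acid, from (R)-3-bromo-2-hydroxy-2-methylpropanoic acid) are placed on an acyclic C8/C9 syn-diol.
3. The key disconnection is C7–C8, made with reversed polarity. A 2-(methoxycarbonyl)allylindium (a β-acrylate anion, i.e. an ester homoenolate equivalent) adds through its β-carbon C7 to the aldehyde carbon C8 of an α-hydroxy aldehyde. Chelation plus a chair transition state set C7 and C8 from C9.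
4. Both partners come from one enantioselective Morita–Baylis–Hillman adduct of an acrylate with glyoxal mono(dimethyl acetal). SN2′ bromination gives the nucleophilic half (C6, C7, C11–C13). Cross-metathesis with (Z)-1-iodo-2-methylhexa-1,5-diene (carbocupration of propyne) gives the electrophilic half (C1–C5, C8–C10, C14, C15).

Assumption: locants C1–C15 in the text are the germacrane locants of the target (lactone carbonyl C12, exocyclic methylene C13, ester carbon C14, ring methyl C15). Commercial 60 % aqueous 2,2-dimethoxyacetaldehyde is dried before step 1, and catalysts (β-isocupreidine, Hoveyda–Grubbs II, NiCl2, Dowex) are not counted as starting materials.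

**Route**

Step 1
Reactants: 1 1,1,1,3,3,3-hexafluoropropan-2-yl acrylate; 2 2,2-dimethoxyacetaldehyde
Product: 4 methyl (3S)-3-hydroxy-4,4-dimethoxy-2-methylidenebutanoate, via HFIP ester 3 (not isolated)
Conditions: β-isocupreidine (10 mol%), DMF, −55 °C; then MeOH, Et3N (cat.), 25 °C
Reagents that add atoms: methanol (CO)
Why: Asymmetric Morita–Baylis–Hillman reaction in which the bifunctional cinchona catalyst lets the acrylate attack one aldehyde face, in the same sense as for aliphatic aldehydes (here 3S, because CH(OMe)2 outranks the acrylate carbon, which sets C9), after which the activated HFIP ester is exchanged for OMe by base-catalysed transesterification.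

Step 2
Reactants: 4 methyl (3S)-3-hydroxy-4,4-dimethoxy-2-methylidenebutanoate
Product: 5 methyl (2Z)-2-(bromomethyl)-4,4-dimethoxybut-2-enoate
Conditions: NBS, Me2S, CH2Cl2, 0 → 25 °C
Reagents that add atoms: N-bromosuccinimide (O=C1CCC(=O)N1Br)
Why: Corey–Kim-type activation turns the allylic OH into an alkoxysulfonium group that bromide displaces in SN2′ fashion, giving the thermodynamically preferred Z 2-(bromomethyl)enoate (CH(OMe)2 trans to CO2Me) under non-acidic conditions that spare the acetal; the stereocentre is erased on purpose.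

Step 3
Reactants: 6 but-3-en-1-ylmagnesium bromide; 7 propyne
Product: 10 (1Z)-1-iodo-2-methylhexa-1,5-diene, via butenylcopper 8 (not isolated), via alkenylcopper 9 (not isolated)
Conditions: CuBr·SMe2, Et2O/Me2S, −45 °C; propyne, −25 °C; I2, THF, −50 → 0 °C
Reagents that add atoms: iodine (II)
Why: Normant carbocupration adds the alkylcopper syn across propyne (alkyl to the internal carbon) and iodinolysis proceeds with retention, which fixes the Z trisubstituted alkene (butenyl cis to I) that becomes C4=C5.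

Step 4
Reactants: 4 methyl (3S)-3-hydroxy-4,4-dimethoxy-2-methylidenebutanoate; 10 (1Z)-1-iodo-2-methylhexa-1,5-diene
Product: 11 methyl (2E,6Z)-2-[(1S)-1-hydroxy-2,2-dimethoxyethyl]-7-iodo-6-methylhepta-2,6-dienoate
Conditions: Hoveyda–Grubbs II (5 mol%), 1,4-benzoquinone (10 mol%), 10 (3 equiv), CH2Cl2, 40 °C
Reagents that add atoms: none
Why: Olefin cross-metathesis between a terminal alkene used in excess and the 1,1-disubstituted acrylate, helped by the free allylic OH, gives the trisubstituted enoate with the chain trans to CO2Me (2E, the C1=C10 geometry), while the hindered trisubstituted vinyl iodide and the stereocentre are untouched.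

Step 5
Reactants: 11 methyl (2E,6Z)-2-[(1S)-1-hydroxy-2,2-dimethoxyethyl]-7-iodo-6-methylhepta-2,6-dienoate; 5 methyl (2Z)-2-(bromomethyl)-4,4-dimethoxybut-2-enoate
Product: 13 methyl (2E,6Z)-2-[(1S,2S,3R)-3-(dimethoxymethyl)-1,2-dihydroxy-4-(methoxycarbonyl)pent-4-en-1-yl]-7-iodo-6-methylhepta-2,6-dienoate, via α-hydroxy aldehyde 12 (not isolated)
Conditions: Dowex 50W (H+), THF/H2O, 40 °C; filter; then 5 (1.5 equiv), In powder, NaOAc buffer (pH 5–6), THF/H2O, 25 °C
Reagents that add atoms: water (O)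
Why: Indium-mediated Barbier reaction in which bromide 5 becomes a 2-(methoxycarbonyl)allylindium, a β-acrylate anion (ester homoenolate equivalent) whose C7, the electrophilic β-carbon of enoate 5, attacks the aldehyde carbon C8; indium is chelated by the α-OH of 12 (Cram chelate, C8–OH syn to C9–OH) and the Z-allylindium reacts through a Zimmerman–Traxler chair (C7/C8 syn), so C7 and C8 are both set from C9 with the relative configuration of the target.

Step 6
Reactants: 13 methyl (2E,6Z)-2-[(1S,2S,3R)-3-(dimethoxymethyl)-1,2-dihydroxy-4-(methoxycarbonyl)pent-4-en-1-yl]-7-iodo-6-methylhepta-2,6-dienoate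
Product: 14 methyl (2E,6Z)-2-[(1S,2S,3R)-1-(acetyloxy)-3-(dimethoxymethyl)-2-hydroxy-4-(methoxycarbonyl)pent-4-en-1-yl]-7-iodo-6-methylhepta-2,6-dienoate
Conditions: AcCl (1.05 equiv), 2,4,6-collidine, CH2Cl2, −40 °C
Reagents that add atoms: acetyl chloride (CC(Cl)=O)
Why: Kinetically controlled mono-acylation, because the allylic C9–OH next to the planar C10 is much less hindered than the C8–OH, which sits beside the doubly branched C7; no stereocentre is touched.

Step 7
Reactants: 15 (2R)-3-bromo-2-hydroxy-2-methylpropanoic acid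
Product: 17 (2S)-2,3-dihydroxy-2-methylpropanoic acid, via sodium glycidate 16 (not isolated)
Conditions: NaOH (aq.), 0 → 60 °C; then HCl to pH 1
Reagents that add atoms: sodium hydroxide ([Na+].[OH-])
Why: Intramolecular Williamson closure to the glycidate and SN2 opening by hydroxide at the unhindered CH2 leave the quaternary carbon untouched, so the R bromohydrin gives the S diol (the descriptor changes only through CIP priorities).

Step 8
Reactants: 17 (2S)-2,3-dihydroxy-2-methylpropanoic acid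
Product: 18 methyl (4S)-2,2,4-trimethyl-1,3-dioxolane-4-carboxylate
Conditions: Me2C(OMe)2, MeOH, TsOH (cat.), 50 °C
Reagents that add atoms: 2,2-dimethoxypropane (COC(C)(C)OC); methanol (CO)
Why: Acid-catalysed Fischer esterification with simultaneous transketalisation to the acetonide, as for tartaric acid, with 2,2-dimethoxypropane also scavenging water.

Step 9
Reactants: 18 methyl (4S)-2,2,4-trimethyl-1,3-dioxolane-4-carboxylate
Product: 19 (4S)-2,2,4-trimethyl-1,3-dioxolane-4-carboxylic acid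
Conditions: LiOH, THF/H2O, 0 °C; then 1 M HCl to pH 3, 0 °C
Reagents that add atoms: lithium hydroxide ([Li+].[OH-])
Why: Saponification of the methyl ester, in which the base-stable acetonide survives the brief cold acidification.

Step 10
Reactants: 14 methyl (2E,6Z)-2-[(1S,2S,3R)-1-(acetyloxy)-3-(dimethoxymethyl)-2-hydroxy-4-(methoxycarbonyl)pent-4-en-1-yl]-7-iodo-6-methylhepta-2,6-dienoate; 19 (4S)-2,2,4-trimethyl-1,3-dioxolane-4-carboxylic acid
Product: 21 methyl (2E,6Z)-2-[(1S,2S,3R)-1-(acetyloxy)-3-(dimethoxymethyl)-4-(methoxycarbonyl)-2-{[(4S)-2,2,4-trimethyl-1,3-dioxolane-4-carbonyl]oxy}pent-4-en-1-yl]-7-iodo-6-methylhepta-2,6-dienoate, via acid chloride 20 (not isolated)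
Conditions: 19, 1-chloro-N,N,2-trimethylprop-1-en-1-amine, CH2Cl2, 0 °C; then 14, pyridine, DMAP (cat.), 0 → 25 °C
Reagents that add atoms: none
Why: Neutral acid-chloride formation (Ghosez reagent) keeps the acetonide, and DMAP-catalysed acylation in pyridine esterifies the remaining hindered C8–OH under weakly basic conditions in which 1,2-acetyl migration is slow, so the C9 acetate/C8 ester pattern is kept.

Step 11
Reactants: 21 methyl (2E,6Z)-2-[(1S,2S,3R)-1-(acetyloxy)-3-(dimethoxymethyl)-4-(methoxycarbonyl)-2-{[(4S)-2,2,4-trimethyl-1,3-dioxolane-4-carbonyl]oxy}pent-4-en-1-yl]-7-iodo-6-methylhepta-2,6-dienoate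
Product: 22 methyl (2E,6Z)-2-[(1S,2S,3R)-1-(acetyloxy)-2-{[(2S)-2,3-dihydroxy-2-methylpropanoyl]oxy}-3-formyl-4-(methoxycarbonyl)pent-4-en-1-yl]-7-iodo-6-methylhepta-2,6-dienoate
Conditions: TFA/H2O (9:1), CH2Cl2, 0 °C
Reagents that add atoms: water (O)
Why: Aqueous acid hydrolysis cleaves the dimethyl acetal (to the C6 aldehyde) and the acetonide (to the free diol) in one operation, while the esters, the allylic acetate and the vinyl iodide are inert and the short cold exposure limits enolisation at C7.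

Step 12
Reactants: 22 methyl (2E,6Z)-2-[(1S,2S,3R)-1-(acetyloxy)-2-{[(2S)-2,3-dihydroxy-2-methylpropanoyl]oxy}-3-formyl-4-(methoxycarbonyl)pent-4-en-1-yl]-7-iodo-6-methylhepta-2,6-dienoate
Product: 24 methyl (3aS,4S,5S,6E,10Z,11aR)-5-(acetyloxy)-4-{[(2S)-2,3-dihydroxy-2-methylpropanoyl]oxy}-10-methyl-3-methylidene-2-oxo-2,3,3a,4,5,8,9,11a-octahydrocyclodeca[b]furan-6-carboxylate, via seco hydroxy ester 23 (not isolated)
Conditions: CrCl2 (10 equiv), NiCl2 (1 mol%), DMSO, 0.002 M (syringe pump), 25 °C; then PPTS (cat.), CH2Cl2, 25 °C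
Reagents that add atoms: none
Why: Intramolecular Nozaki–Hiyama–Kishi reaction in which the Z-alkenylchromium (geometry retained) adds chemoselectively to the aldehyde at high dilution to close the ten-membered ring, approaching C6 anti to the C7–C8 bond (Felkin–Anh, reinforced by the 1,3-anti preference relative to the C8 acyloxy group) to give 6R, after which the C6 hydroxyl lactonises 5-exo onto the neighbouring acrylate ester to the trans-fused α-methylene-γ-lactone.

**Compound list**

1 | 1,1,1,3,3,3-hexafluoropropan-2-yl acrylate | C=CC(=O)OC(C(F)(F)F)C(F)(F)F | starting material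
2 | 2,2-dimethoxyacetaldehyde | O=CC(OC)OC | starting material
3 | 1,1,1,3,3,3-hexafluoropropan-2-yl (3S)-3-hydroxy-4,4-dimethoxy-2-methylidenebutanoate | C=C(C(=O)OC(C(F)(F)F)C(F)(F)F)[C@H](O)C(OC)OC | intermediate
4 | methyl (3S)-3-hydroxy-4,4-dimethoxy-2-methylidenebutanoate | C=C(C(=O)OC)[C@H](O)C(OC)OC | intermediate
5 | methyl (2Z)-2-(bromomethyl)-4,4-dimethoxybut-2-enoate | BrC/C(C(=O)OC)=C\C(OC)OC | intermediate
6 | but-3-en-1-ylmagnesium bromide | C=CCC[Mg]Br | starting material
7 | propyne | CC#C | starting material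
8 | but-3-en-1-ylcopper(I) | C=CCC[Cu] | intermediate
9 | [(1Z)-2-methylhexa-1,5-dien-1-yl]copper(I) | [Cu]/C=C(/C)CCC=C | intermediate
10 | (1Z)-1-iodo-2-methylhexa-1,5-diene | I/C=C(/C)CCC=C | intermediate
11 | methyl (2E,6Z)-2-[(1S)-1-hydroxy-2,2-dimethoxyethyl]-7-iodo-6-methylhepta-2,6-dienoate | COC(=O)/C(=C/CC/C(C)=C\I)[C@H](O)C(OC)OC | intermediate
12 | methyl (2E,6Z)-2-[(1S)-1-hydroxy-2-oxoethyl]-7-iodo-6-methylhepta-2,6-dienoate | COC(=O)/C(=C/CC/C(C)=C\I)[C@H](O)C=O | intermediate
13 | methyl (2E,6Z)-2-[(1S,2S,3R)-3-(dimethoxymethyl)-1,2-dihydroxy-4-(methoxycarbonyl)pent-4-en-1-yl]-7-iodo-6-methylhepta-2,6-dienoate | COC(=O)/C(=C/CC/C(C)=C\I)[C@H](O)[C@@H](O)[C@@H](C(=C)C(=O)OC)C(OC)OC | intermediate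
14 | methyl (2E,6Z)-2-[(1S,2S,3R)-1-(acetyloxy)-3-(dimethoxymethyl)-2-hydroxy-4-(methoxycarbonyl)pent-4-en-1-yl]-7-iodo-6-methylhepta-2,6-dienoate | COC(=O)/C(=C/CC/C(C)=C\I)[C@H](OC(C)=O)[C@@H](O)[C@@H](C(=C)C(=O)OC)C(OC)OC | intermediate
15 | (2R)-3-bromo-2-hydroxy-2-methylpropanoic acid | OC(=O)[C@@](C)(O)CBr | starting material
16 | sodium (2S)-2-methyloxirane-2-carboxylate | [Na+].[O-]C(=O)[C@@]1(C)OC1 | intermediate
17 | (2S)-2,3-dihydroxy-2-methylpropanoic acid | OC(=O)[C@@](C)(O)CO | intermediate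
18 | methyl (4S)-2,2,4-trimethyl-1,3-dioxolane-4-carboxylate | COC(=O)[C@@]1(C)OC(C)(C)OC1 | intermediate
19 | (4S)-2,2,4-trimethyl-1,3-dioxolane-4-carboxylic acid | OC(=O)[C@@]1(C)OC(C)(C)OC1 | intermediate
20 | (4S)-2,2,4-trimethyl-1,3-dioxolane-4-carbonyl chloride | ClC(=O)[C@@]1(C)OC(C)(C)OC1 | intermediate
21 | methyl (2E,6Z)-2-[(1S,2S,3R)-1-(acetyloxy)-3-(dimethoxymethyl)-4-(methoxycarbonyl)-2-{[(4S)-2,2,4-trimethyl-1,3-dioxolane-4-carbonyl]oxy}pent-4-en-1-yl]-7-iodo-6-methylhepta-2,6-dienoate | COC(=O)/C(=C/CC/C(C)=C\I)[C@H](OC(C)=O)[C@@H](OC(=O)[C@@]1(C)OC(C)(C)OC1)[C@@H](C(=C)C(=O)OC)C(OC)OC | intermediate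
22 | methyl (2E,6Z)-2-[(1S,2S,3R)-1-(acetyloxy)-2-{[(2S)-2,3-dihydroxy-2-methylpropanoyl]oxy}-3-formyl-4-(methoxycarbonyl)pent-4-en-1-yl]-7-iodo-6-methylhepta-2,6-dienoate | COC(=O)/C(=C/CC/C(C)=C\I)[C@H](OC(C)=O)[C@@H](OC(=O)[C@@](C)(O)CO)[C@@H](C(=C)C(=O)OC)C=O | intermediate
23 | methyl (1E,5Z,7R,8S,9S,10S)-10-(acetyloxy)-9-{[(2S)-2,3-dihydroxy-2-methylpropanoyl]oxy}-7-hydroxy-8-(3-methoxy-3-oxoprop-1-en-2-yl)-5-methylcyclodeca-1,5-diene-1-carboxylate | O[C@@H]1/C=C(/C)CC/C=C(/C(=O)OC)[C@H](OC(C)=O)[C@@H](OC(=O)[C@@](C)(O)CO)[C@H]1C(=C)C(=O)OC | intermediate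
24 | methyl (3aS,4S,5S,6E,10Z,11aR)-5-(acetyloxy)-4-{[(2S)-2,3-dihydroxy-2-methylpropanoyl]oxy}-10-methyl-3-methylidene-2-oxo-2,3,3a,4,5,8,9,11a-octahydrocyclodeca[b]furan-6-carboxylate (CNP0197537.1; germacrane descriptors 6R,7S,8S,9S) | C=C1C(=O)O[C@@H]2/C=C(/C)CC/C=C(/C(=O)OC)[C@H](OC(C)=O)[C@@H](OC(=O)[C@@](C)(O)CO)[C@@H]12 | target

**Step count and risks**

Total step count: 12. Longest linear sequence: 7 steps (1, 4, 5, 6, 10, 11, 12).

The three steps most likely to fail:

Step 12 (ten-membered ring closure with control of C6). The C6 configuration rests on a substrate-control argument inside a macrocyclic transition state. The fallback sets out from 23 and comes back at 24. The chromium reaction is worked up without the acid treatment and the seco alcohol 23 is isolated as its C6 epimer mixture. It is oxidised (Dess–Martin periodinane, NaHCO3, CH2Cl2) to the macrocyclic enone methyl (1E,5Z,8R,9S,10S)-10-(acetyloxy)-9-{[(2S)-2,3-dihydroxy-2-methylpropanoyl]oxy}-8-(3-methoxy-3-oxoprop-1-en-2-yl)-5-methyl-7-oxocyclodeca-1,5-diene-1-carboxylate F1. C6 is then set by reagent control with (R)-Me-CBS/catecholborane at −78 °C (alkenyl as the large group), which returns 6R-23; PPTS closes the lactone to 24.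

Step 5 (the indium coupling). The free α-hydroxy aldehyde 12 may enolise at C9 in water, and the syn,syn selectivity depends on chelation. The fallback sets out from 5 (used with 12) and comes back at 13. Bromide 5 is converted by Pd-catalysed borylation (B2pin2, Pd2(dba)3, toluene, 50 °C) into the allylboronate methyl (2E)-4,4-dimethoxy-2-[(4,4,5,5-tetramethyl-1,3,2-dioxaborolan-2-yl)methyl]but-2-enoate F2. 12 is extracted into CH2Cl2 and treated with F2 over 4 Å sieves. The α-hydroxyl binds to boron and the Z-allyl group is delivered intramolecularly through a chair (hydroxyl-directed allylboration), which again gives the syn,syn diol 13 after triethanolamine work-up, with no water and no metal salts present.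

Step 6 (telling the two secondary hydroxyls apart with a small acylating agent). The fallback sets out from 13 and comes back at 21.
- A bulkier, non-migrating group is put on first: TESCl/imidazole (DMF, −40 °C) gives the C9 silyl ether methyl (2E,6Z)-2-[(1S,2S,3R)-3-(dimethoxymethyl)-2-hydroxy-4-(methoxycarbonyl)-1-[(triethylsilyl)oxy]pent-4-en-1-yl]-7-iodo-6-methylhepta-2,6-dienoate F3.
- The C8–OH is esterified with acid chloride 20 (pyridine, DMAP) to methyl (2E,6Z)-2-[(1S,2S,3R)-3-(dimethoxymethyl)-4-(methoxycarbonyl)-1-[(triethylsilyl)oxy]-2-{[(4S)-2,2,4-trimethyl-1,3-dioxolane-4-carbonyl]oxy}pent-4-en-1-yl]-7-iodo-6-methylhepta-2,6-dienoate F4.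
- HF·pyridine (THF/pyridine, 0 °C) frees the C9 alcohol methyl (2E,6Z)-2-[(1S,2S,3R)-3-(dimethoxymethyl)-1-hydroxy-4-(methoxycarbonyl)-2-{[(4S)-2,2,4-trimethyl-1,3-dioxolane-4-carbonyl]oxy}pent-4-en-1-yl]-7-iodo-6-methylhepta-2,6-dienoate F5.
- Ac2O/pyridine/DMAP then gives 21.

A silyl chloride discriminates the hindered C8–OH far better than acetyl chloride does, and a silyl ether cannot migrate during the C8 esterification.

Further compounds
F1 | step 12 | methyl (1E,5Z,8R,9S,10S)-10-(acetyloxy)-9-{[(2S)-2,3-dihydroxy-2-methylpropanoyl]oxy}-8-(3-methoxy-3-oxoprop-1-en-2-yl)-5-methyl-7-oxocyclodeca-1,5-diene-1-carboxylate | O=C1/C=C(/C)CC/C=C(/C(=O)OC)[C@H](OC(C)=O)[C@@H](OC(=O)[C@@](C)(O)CO)[C@H]1C(=C)C(=O)OC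
F2 | step 5 | methyl (2E)-4,4-dimethoxy-2-[(4,4,5,5-tetramethyl-1,3,2-dioxaborolan-2-yl)methyl]but-2-enoate | CC1(C)OB(C/C(C(=O)OC)=C\C(OC)OC)OC1(C)C
F3 | step 6 | methyl (2E,6Z)-2-[(1S,2S,3R)-3-(dimethoxymethyl)-2-hydroxy-4-(methoxycarbonyl)-1-[(triethylsilyl)oxy]pent-4-en-1-yl]-7-iodo-6-methylhepta-2,6-dienoate | COC(=O)/C(=C/CC/C(C)=C\I)[C@H](O[Si](CC)(CC)CC)[C@@H](O)[C@@H](C(=C)C(=O)OC)C(OC)OC
F4 | step 6 | methyl (2E,6Z)-2-[(1S,2S,3R)-3-(dimethoxymethyl)-4-(methoxycarbonyl)-1-[(triethylsilyl)oxy]-2-{[(4S)-2,2,4-trimethyl-1,3-dioxolane-4-carbonyl]oxy}pent-4-en-1-yl]-7-iodo-6-methylhepta-2,6-dienoate | COC(=O)/C(=C/CC/C(C)=C\I)[C@H](O[Si](CC)(CC)CC)[C@@H](OC(=O)[C@@]1(C)OC(C)(C)OC1)[C@@H](C(=C)C(=O)OC)C(OC)OC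
F5 | step 6 | methyl (2E,6Z)-2-[(1S,2S,3R)-3-(dimethoxymethyl)-1-hydroxy-4-(methoxycarbonyl)-2-{[(4S)-2,2,4-trimethyl-1,3-dioxolane-4-carbonyl]oxy}pent-4-en-1-yl]-7-iodo-6-methylhepta-2,6-dienoate | COC(=O)/C(=C/CC/C(C)=C\I)[C@H](O)[C@@H](OC(=O)[C@@]1(C)OC(C)(C)OC1)[C@@H](C(=C)C(=O)OC)C(OC)OC
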